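## Retrosynthetic overview

1. The target is a cis-fused hydroazulene. Ring A is seven-membered (C-1 bears =CH2, C-5 is CMe2) and ring B is five-membered. The quaternary carbon Cq (C-9) of ring B, bonded to CH3, the ring-fusion CH C-11, the ring CH2 C-8 and the bicycle carbon Ca, carries a 2,7-dioxabicyclo[3.2.1]octan-3-one. Last disconnections: C=CH2 from the C-1 ketone, acetate from the alcohol, acetal-lactone from lactol plus carboxylic acid.
2. The Ca–Cb bond comes from Michael addition of a γ-lactone enolate to (S)-5-silyloxy-5,6-dihydropyran-2-one, followed by α-hydroxylation; Ca is tied to C-8 by a removable iodolactone. The Ca–C(acetal) bond comes from one-carbon homologation of a formyl group on Cq.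
3. Strategic feature: Cq is the terminus of a 1,2-acyl shift. The Cq–C-8 bond of ring B forms when a cis-fused 3-methyl-2,3-epoxycyclohexanone contracts to a 2-formyl-2-methylcyclopentanone, whose formyl carbon is Ca.
4. The epoxy ketone comes from the enone, made by enantioselective Diels–Alder reaction of 4,4-dimethylcyclohept-2-enone with a 2-silyloxypentadiene and Saegusa–Ito oxidation. The cycloheptenone comes from cycloheptane-1,3-dione by two separate methylations and carbonyl transposition.
5. Ring order: ring A (starting material), six-membered precursor of ring B (step 6), ring B by contraction (step 11), temporary iodolactone (step 16), γ-lactone that becomes the tetrahydrofuran ring (step 21), bridging δ-lactone (step 25).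

Key step: step 11

Labels: C-1 to C-11 are the ring carbons: C-1 (=CH2 in the target), C-2 to C-4 (CH2), C-5 (CMe2), C-6 (ring-fusion CH), C-7 and C-8 (ring B CH2 in the target), C-9 = Cq, C-10 (ring B carbon before step 11, side-chain carbon Ca afterwards), C-11 (ring-fusion CH next to C-1). Bicycle carbons: Ca, C(acetal), Cb (CH bonded to Ca), C(OAc), C(lactone), Ce (CH–CO2Me).

Assumption: the (S)-oxazaborolidinium catalyst of step 6 is taken to direct the diene to the enone face that gives the C-6/C-11 configuration of the target; if the sense is the reverse, the (R)-catalyst is used.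

Remark: the configuration of the carbinol carbon C-1 made in step 7 (drawn cis to the C-11–C-9 bond), the configuration at C-9 in 10 to 12 and the E/Z ratio of 16 are of no consequence, since these elements are removed later.

## Route

Step 1
Reactants: 1 cycloheptane-1,3-dione
Product: 2 3-ethoxycyclohept-2-en-1-one
Conditions: EtOH, TsOH·H2O (catalytic), toluene, reflux, Dean–Stark trap
Reagents that add atoms: ethanol, CCO
Why: Acid-catalysed O-alkylation of the cyclic 1,3-dione with azeotropic removal of water gives the vinylogous ester needed for a Stork–Danheiser sequence, and no stereocentre is formed.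

Step 2
Reactants: 2 3-ethoxycyclohept-2-en-1-one; 3 iodomethane
Product: 4 3-ethoxy-7-methylcyclohept-2-en-1-one (racemic)
Conditions: LiN(iPr)2 (1.1 equiv), THF, −78 °C; then MeI (1.2 equiv), −78 → 0 °C
Reagents that add atoms: none
Why: Kinetic deprotonation of a 3-alkoxyenone by the lithium amide takes place at the α′-carbon next to the carbonyl group and the enolate is C-methylated once (Stork–Danheiser alkylation); the new stereocentre is racemic and disappears in step 3.

Step 3
Reactants: 4 3-ethoxy-7-methylcyclohept-2-en-1-one; 3 iodomethane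
Product: 5 3-ethoxy-7,7-dimethylcyclohept-2-en-1-one
Conditions: LiN(iPr)2 (1.2 equiv), THF, −78 °C; then MeI (1.5 equiv), DMPU, −78 → 0 °C
Reagents that add atoms: none
Why: A second kinetic α′-deprotonation gives the fully substituted enolate, whose methylation (Stork–Danheiser alkylation) builds the gem-dimethyl carbon and removes the stereocentre of 4; running the two methylations as separate operations lets each one be driven to completion.

Step 4
Reactants: 5 3-ethoxy-7,7-dimethylcyclohept-2-en-1-one
Product: 7 4,4-dimethylcyclohept-2-en-1-one, via allylic alcohol 6 (not isolated)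
Conditions: LiAlH4, Et2O, 0 °C; then 2 M HCl, THF, rt
Reagents that add atoms: water, O
Why: 1,2-Reduction of the vinylogous ester followed by acid hydrolysis of the allylic enol ether and loss of water transposes the carbonyl group (Stork–Danheiser transposition) and places the gem-dimethyl carbon at the γ-position of the new enone.

Step 5
Reactants: 8 (E)-pent-3-en-2-one
Product: 9 (E)-tert-butyldimethyl(penta-1,3-dien-2-yloxy)silane
Conditions: tBuMe2SiOTf, Et3N, Et2O, 0 °C
Reagents that add atoms: tert-butyldimethylsilyl trifluoromethanesulfonate, CC(C)(C)[Si](C)(C)OS(=O)(=O)C(F)(F)F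
Why: Soft enolisation of the methyl ketone with silyl triflate and amine removes a proton from the α′-methyl group and gives the cross-conjugated 2-silyloxydiene with the (E)-propenyl unit intact, so that no substituent points into the diene cavity.

Step 6
Reactants: 7 4,4-dimethylcyclohept-2-en-1-one; 9 (E)-tert-butyldimethyl(penta-1,3-dien-2-yloxy)silane
Product: 10 cis-fused Diels–Alder adduct (ring A ketone at C-1, silyl enol ether C-8(OTBS)=C-10, CH3 on C-9 cis to C-1)
Conditions: (S)-3,3-diphenyl-1-(2-methylphenyl)hexahydropyrrolo[1,2-c][1,3,2]oxazaborole (20 mol %), HN(SO2CF3)2 (16 mol %), CH2Cl2, −78 → −40 °C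
Reagents that add atoms: none
Why: Enantioselective Diels–Alder reaction of a 2-cycloalkenone with a 2-silyloxydiene under a cationic chiral oxazaborolidine, in which the silyloxy and methyl groups both make the CH2 terminus the nucleophilic end that bonds to the enone β-carbon C-6, suprafacial addition gives the cis ring fusion, and the catalyst selects the enone face so that C-6 and C-11 are set in the sense of the target.

Step 7
Reactants: 10 cis-fused Diels–Alder adduct
Product: 11 ring A alcohol (C-1 OH cis to the C-11–C-9 bond, silyl enol ether retained)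
Conditions: LiAlH4, Et2O, −78 °C; aq. KNaC4H4O6 work-up
Reagents that add atoms: none
Why: Hydride addition to the saturated ketone at low temperature leaves the silyl enol ether untouched and is expected from the face away from the ring B branch at C-11, and the new carbinol centre is removed again in step 28.

Step 8
Reactants: 11 ring A alcohol
Product: 12 C-1 tert-butyldiphenylsilyl ether of 11
Conditions: tBuPh2SiCl, imidazole, DMAP (catalytic), DMF, 40 °C
Reagents that add atoms: tert-butyl(chloro)diphenylsilane, CC(C)(C)[Si](Cl)(c1ccccc1)c1ccccc1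
Why: Silylation of the secondary alcohol masks the ring A oxygen as an acid-stable ether, so that the ring-fusion CH C-11 is not activated by a carbonyl group in the epoxidation and in the key step.

Step 9
Reactants: 12 C-1 silyl ether
Product: 13 cis-fused enone (C-8 ketone, C-10=C-9 alkene with CH3 on C-9, C-1 OTBDPS)
Conditions: Pd(OAc)2 (1.1 equiv), MeCN, 40 °C
Reagents that add atoms: none
Why: Saegusa–Ito oxidation, in which divalent palladium converts the regiodefined silyl enol ether into the palladium enolate bound at C-10, whose β-hydride elimination can only involve C-9 and so gives the 3-methylcyclohexenone while removing the stereocentre at C-9.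

Step 10
Reactants: 13 cis-fused enone
Product: 14 epoxy ketone (C-10/C-9 epoxide on the face of H-6 and H-11, CH3 on C-9 on the face of ring A)
Conditions: 30 % H2O2, NaOH (catalytic), MeOH, 0 °C
Reagents that add atoms: hydrogen peroxide, OO
Why: Nucleophilic epoxidation of the β,β-disubstituted enone (Weitz–Scheffer reaction), in which the hydroperoxide anion adds axially to C-9 anti to the pseudoaxial C-11–C-1 bond, that is on the convex face carrying H-6 and H-11, and ring closure on the same face sets both epoxide stereocentres.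

Step 11
Reactants: 14 epoxy ketone
Product: 15 keto aldehyde (cis-hydroazulene, C-8 ketone, Cq with CH3 syn to ring A and CHO on the face of H-6 and H-11, C-1 OTBDPS)
Conditions: BF3·OEt2 (1.2 equiv), toluene, 0 °C, short reaction time; aq. NaHCO3 quench
Reagents that add atoms: none
Why: BF3 binds the epoxide oxygen, the C-9–O bond at the tertiary, methyl-bearing carbon lengthens, the ketone carbon C-8 moves its bond from C-10 to C-9 on the side opposite to the leaving oxygen, and C-10 with its oxygen becomes the formyl group. The closest known reaction is the Lewis-acid rearrangement of 2,3-epoxycyclohexanones to 2-formylcyclopentanones, a semipinacol 1,2-acyl shift. No cyclisation mode applies to ring B, because the five-membered ring arises when C-8 exchanges its bond to C-10 for a bond to C-9 and C-10 is extruded from the six-membered ring. The one new stereocentre, Cq, is set by inversion at C-9: the epoxide oxygen lies on the face of H-6 and H-11, so the formyl group ends on that face and CH3 stays syn to ring A. The step needs the acyl shift to win over hydride shift from C-10 and over loss of H-11; an acyl carbon shifts more readily than hydrogen in these openings, and with a silyl ether and no carbonyl group at C-1 the proton H-11 is not acidified and a β,γ-epoxy ketone elimination is not possible.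

Step 12
Reactants: 15 keto aldehyde
Product: 16 methyl enol ether (Cq–CH=CH–OMe, E/Z mixture, C-8 ketone retained)
Conditions: Ph3P(CH2OMe)Cl, KN(SiMe3)2, THF, 0 °C; then 15, −78 → 0 °C
Reagents that add atoms: (methoxymethyl)triphenylphosphonium chloride, COC[P+](c1ccccc1)(c1ccccc1)c1ccccc1.[Cl-]
Why: Wittig methoxymethylenation adds the one-carbon unit C(acetal) to the non-enolisable aldehyde much faster than to the neopentyl ring B ketone, and both enol ether isomers converge in step 15.

Step 13
Reactants: 16 methyl enol ether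
Product: 17 vinyl triflate (C-7=C-8–OTf)
Conditions: KN(SiMe3)2, THF, −78 °C; then PhN(SO2CF3)2
Reagents that add atoms: N-phenylbis(trifluoromethanesulfonimide), O=S(=O)(N(c1ccccc1)S(=O)(=O)C(F)(F)F)C(F)(F)F
Why: The ring B ketone can enolise only toward C-7 because Cq is quaternary, so the potassium enolate is trapped on oxygen as a single vinyl triflate.

Step 14
Reactants: 17 vinyl triflate
Product: 18 cyclopentene (C-7=C-8, enol ether side chain retained)
Conditions: Pd(OAc)2 (5 mol %), PPh3 (10 mol %), Bu3N, HCO2H, DMF, 60 °C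
Reagents that add atoms: none
Why: Palladium-catalysed formate reduction of a vinyl triflate (oxidative addition to zerovalent palladium, formate exchange, loss of CO2 and reductive elimination) replaces the triflate by hydrogen under buffered conditions that spare the enol ether.

Step 15
Reactants: 18 cyclopentene
Product: 20 γ,δ-unsaturated acid (Cq–CH2–CO2H), via aldehyde 19 (not isolated)
Conditions: 1 M HCl, THF, rt; then NaClO2, NaH2PO4, 2-methyl-2-butene, tBuOH/H2O, rt
Reagents that add atoms: water, O; sodium chlorite, [Na+].[O-]Cl=O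
Why: Mild acid hydrolysis of the enol ether unmasks the homologated aldehyde, which chlorite oxidises in the same flask (Pinnick oxidation) to the acid without touching the ring alkene or the silyl ether.

Step 16
Reactants: 20 γ,δ-unsaturated acid
Product: 21 iodolactone (γ-lactone O on C-8 cis to Ca, I on C-7 trans to O)
Conditions: I2, NaHCO3, MeCN/H2O, 0 °C, dark
Reagents that add atoms: iodine, II
Why: Iodolactonisation, in which the carboxylate held on the face of H-6 and H-11 by Cq opens the iodonium ion anti at C-8 in a 5-exo closure, gives the cis-fused γ-lactone, sets C-7 and C-8 and ties Ca into a rigid ring with the angular CH3 on its convex face.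

Step 17
Reactants: 22 (S)-but-3-ene-1,2-diol; 23 acryloyl chloride
Product: 24 (S)-2-hydroxybut-3-en-1-yl acrylate
Conditions: 2,4,6-collidine, CH2Cl2, −78 °C
Reagents that add atoms: none
Why: At low temperature with a hindered pyridine base the acyl chloride esterifies the primary hydroxyl group of the 1,2-diol much faster than the secondary one, and the stereocentre comes unchanged from the diol.

Step 18
Reactants: 24 (S)-2-hydroxybut-3-en-1-yl acrylate
Product: 25 (S)-2-(tert-butyldimethylsilyloxy)but-3-en-1-yl acrylate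
Conditions: tBuMe2SiOTf, 2,6-lutidine, CH2Cl2, −78 °C
Reagents that add atoms: tert-butyldimethylsilyl trifluoromethanesulfonate, CC(C)(C)[Si](C)(C)OS(=O)(=O)C(F)(F)F
Why: Silylation of the secondary alcohol with silyl triflate and a hindered base is faster than acyl migration and does not touch the stereocentre.

Step 19
Reactants: 25 (S)-2-(tert-butyldimethylsilyloxy)but-3-en-1-yl acrylate
Product: 26 (S)-5-(tert-butyldimethylsilyloxy)-5,6-dihydro-2H-pyran-2-one
Conditions: second-generation Grubbs catalyst RuCl2(=CHPh)(PCy3)(H2IMes) (5 mol %), CH2Cl2, reflux, high dilution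
Reagents that add atoms: none
Why: Ring-closing metathesis of the acrylate with the terminal alkene forms the α,β-unsaturated δ-lactone with loss of ethylene and leaves the stereocentre untouched.

Step 20
Reactants: 21 iodolactone; 26 (S)-5-(tert-butyldimethylsilyloxy)-5,6-dihydro-2H-pyran-2-one
Product: 28 Michael–hydroxylation product (iodolactone bearing on Ca a 3-hydroxy-5-silyloxy-2-oxotetrahydropyran-4-yl group, OH and OTBS both trans to Ca), via sodium enolate 27 (not isolated)
Conditions: NaN(SiMe3)2, THF, −78 °C; then 26, −78 °C; then 2-(phenylsulfonyl)-3-phenyloxaziridine, −78 °C; AcOH quench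
Reagents that add atoms: 2-(phenylsulfonyl)-3-phenyloxaziridine, O=S(=O)(N1OC1c1ccccc1)c1ccccc1
Why: Michael addition of a lactone enolate to an α,β-unsaturated lactone followed by electrophilic hydroxylation of the enolate so formed, in which the donor reacts on the convex face of the cis-fused lactone (syn to the angular CH3, anti to ring B) and sets Ca, the acceptor is attacked anti to its pseudoaxial silyloxy group and sets Cb, and the oxaziridine approaches anti to the new β-substituent and sets Ce.

Step 21
Reactants: 28 Michael–hydroxylation product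
Product: 30 bis-lactone (γ-lactone from the Ca carboxyl to the Ce oxygen, trans-fused to the δ-lactone, C-7=C-8 alkene), via seco acid 29 (not isolated)
Conditions: Zn dust, AcOH/THF, rt; filter; then EDC·HCl [N-(3-dimethylaminopropyl)-N′-ethylcarbodiimide hydrochloride], DMAP, CH2Cl2, 0 °C → rt
Reagents that add atoms: none
Why: Zinc reduces the β-iodo lactone with anti elimination to the ring B alkene and the free acid (reversal of the iodolactonisation), and carbodiimide activation then closes the γ-lactone onto the only free hydroxyl group (Steglich lactonisation), which forms the later C(acetal)–O–Ce link without touching a stereocentre.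

Step 22
Reactants: 30 bis-lactone
Product: 31 saturated bis-lactone (C-7 and C-8 now CH2)
Conditions: H2 (1 atm), Pd/C (10 %), EtOAc, rt
Reagents that add atoms: none
Why: Heterogeneous hydrogenation saturates the cis-disubstituted cyclopentene, the only C=C bond present, which completes the removal of the ring B carbonyl function and creates no stereocentre.

Step 23
Reactants: 31 saturated bis-lactone
Product: 33 carboxylic acid (γ-lactone retained, Ce–CO2Me, C(OAc) carbon as CH(OTBS)–CO2H), via hydroxy ester 32 (not isolated)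
Conditions: Et3N (0.2 equiv), MeOH, rt; AcOH (0.2 equiv), evaporate; then TEMPO (0.2 equiv), PhI(OAc)2 (2.5 equiv), MeCN/H2O, rt
Reagents that add atoms: methanol, CO; water, O
Why: Base-catalysed methanolysis opens the trans-fused α-acyloxy δ-lactone in preference to the γ-lactone, and nitroxyl-catalysed oxidation then takes the liberated primary alcohol through the aldehyde hydrate to the carboxylic acid while no secondary hydroxyl group is free to trap the aldehyde as a lactol.

Step 24
Reactants: 33 carboxylic acid
Product: 34 lactol acid (C(acetal) as hemiacetal in the tetrahydrofuran ring, anomeric mixture)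
Conditions: bis(3-methylbutan-2-yl)borane (4 equiv, from BH3·SMe2 and 2-methyl-2-butene, THF, 0 °C), THF, 0 °C → rt; then 30 % H2O2, pH 7 buffer
Reagents that add atoms: none
Why: The hindered dialkylborane reduces a γ-lactone to the lactol but does not reduce carboxylic esters or the borane-bound carboxylic acid, so only the lactone carbonyl reaches the aldehyde oxidation level.

Step 25
Reactants: 34 lactol acid
Product: 36 hydroxy bicycle (2,7-dioxabicyclo[3.2.1]octan-3-one with free OH on the C(OAc) carbon, C-1 OTBDPS), via silylated bicycle 35 (not isolated)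
Conditions: CF3CO2H, CH2Cl2, 0 °C; then CF3CO2H/H2O (9:1), rt; evaporate from toluene
Reagents that add atoms: none
Why: Acid ionises the lactol to the cyclic oxocarbenium ion, which the carboxylic acid on the cis side chain captures in a six-membered ring closure to give the bridged acyloxy acetal, whose acetal configuration is fixed by the bridge, and the aqueous acid then cleaves the tert-butyldimethylsilyl ether while the diphenylsilyl ether stays.

Step 26
Reactants: 36 hydroxy bicycle
Product: 37 acetate (C-1 OTBDPS)
Conditions: Ac2O, pyridine, DMAP (catalytic), CH2Cl2, 0 °C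
Reagents that add atoms: acetic anhydride, CC(=O)OC(C)=O
Why: Nucleophile-catalysed acetylation of the α-hydroxy lactone proceeds under mild conditions that do not open the acyloxy acetal and do not change a stereocentre.

Step 27
Reactants: 37 acetate
Product: 38 C-1 alcohol
Conditions: HF·pyridine, pyridine/THF, 0 °C → rt
Reagents that add atoms: none
Why: Fluoride cleavage of the silyl ether under buffered, non-basic conditions spares the acetate, the methyl ester and the acyloxy acetal.

Step 28
Reactants: 38 C-1 alcohol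
Product: 39 C-1 ketone
Conditions: Dess–Martin periodinane, NaHCO3, CH2Cl2, rt
Reagents that add atoms: none
Why: Oxidation of the secondary alcohol with the hypervalent iodine reagent is neutral, so the cis ring fusion at C-11 next to the new ketone is not epimerised.

Step 29
Reactants: 39 C-1 ketone
Product: 40 CNP0215240.1 (target)
Conditions: Zn, CH2Br2, TiCl4, THF (reagent aged at 5 °C); then 39, CH2Cl2, 0 °C → rt
Reagents that add atoms: dibromomethane, BrCBr
Why: Lombardo methylenation with the non-basic zinc–titanium methylene reagent converts the hindered, enolisable ketone into the exocyclic alkene without epimerising C-11 and without attacking the ester, lactone or acetate groups.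

## Compound list

1 | cycloheptane-1,3-dione | O=C1CCCCC(=O)C1 | starting material
2 | 3-ethoxycyclohept-2-en-1-one | CCOC1=CC(=O)CCCC1 | intermediate
3 | iodomethane | CI | starting material
4 | 3-ethoxy-7-methylcyclohept-2-en-1-one (racemic) | CCOC1=CC(=O)C(C)CCC1 | intermediate
5 | 3-ethoxy-7,7-dimethylcyclohept-2-en-1-one | CCOC1=CC(=O)C(C)(C)CCC1 | intermediate
6 | 3-ethoxy-7,7-dimethylcyclohept-2-en-1-ol (racemic) | CCOC1=CC(O)C(C)(C)CCC1 | intermediate
7 | 4,4-dimethylcyclohept-2-en-1-one | O=C1C=CC(C)(C)CCC1 | intermediate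
8 | (E)-pent-3-en-2-one | C/C=C/C(C)=O | starting material
9 | (E)-tert-butyldimethyl(penta-1,3-dien-2-yloxy)silane | C/C=C/C(=C)O[Si](C)(C)C(C)(C)C | intermediate
10 | cis-fused Diels–Alder adduct: C-1 ketone, C-8(OTBS)=C-10 enol ether, C-9 CH3 cis to C-1 | O=C1CCCC(C)(C)[C@@H]2CC(O[Si](C)(C)C(C)(C)C)=C[C@H](C)[C@H]12 | intermediate
11 | C-1 alcohol of 10 (OH cis to the C-11–C-9 bond) | O[C@@H]1CCCC(C)(C)[C@@H]2CC(O[Si](C)(C)C(C)(C)C)=C[C@H](C)[C@H]12 | intermediate
12 | C-1 tert-butyldiphenylsilyl ether of 11 | CC(C)(C)[Si](c5ccccc5)(c6ccccc6)O[C@@H]1CCCC(C)(C)[C@@H]2CC(O[Si](C)(C)C(C)(C)C)=C[C@H](C)[C@H]12 | intermediate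
13 | cis-fused enone: C-8 ketone, C-10=C-9(CH3), C-1 OTBDPS | CC(C)(C)[Si](c5ccccc5)(c6ccccc6)O[C@@H]1CCCC(C)(C)[C@@H]2CC(=O)C=C(C)[C@H]12 | intermediate
14 | epoxy ketone: C-10/C-9 epoxide on the face of H-6 and H-11 | CC(C)(C)[Si](c5ccccc5)(c6ccccc6)O[C@@H]1CCCC(C)(C)[C@@H]2CC(=O)[C@H]3O[C@@]3(C)[C@H]12 | intermediate
15 | keto aldehyde: cis-hydroazulene, C-8 ketone, Cq with CH3 syn to ring A and CHO on the face of H-6/H-11 | CC(C)(C)[Si](c5ccccc5)(c6ccccc6)O[C@@H]1CCCC(C)(C)[C@@H]2CC(=O)[C@@](C)(C=O)[C@H]12 | intermediate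
16 | methyl enol ether Cq–CH=CH–OMe (E/Z mixture), C-8 ketone | CC(C)(C)[Si](c5ccccc5)(c6ccccc6)O[C@@H]1CCCC(C)(C)[C@@H]2CC(=O)[C@@](C)(C=COC)[C@H]12 | intermediate
17 | vinyl triflate C-7=C-8(OTf) | CC(C)(C)[Si](c5ccccc5)(c6ccccc6)O[C@@H]1CCCC(C)(C)[C@@H]2C=C(OS(=O)(=O)C(F)(F)F)[C@@](C)(C=COC)[C@H]12 | intermediate
18 | cyclopentene C-7=C-8 with enol ether side chain | CC(C)(C)[Si](c5ccccc5)(c6ccccc6)O[C@@H]1CCCC(C)(C)[C@@H]2C=C[C@@](C)(C=COC)[C@H]12 | intermediate
19 | aldehyde Cq–CH2–CHO | CC(C)(C)[Si](c5ccccc5)(c6ccccc6)O[C@@H]1CCCC(C)(C)[C@@H]2C=C[C@@](C)(CC=O)[C@H]12 | intermediate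
20 | acid Cq–CH2–CO2H | CC(C)(C)[Si](c5ccccc5)(c6ccccc6)O[C@@H]1CCCC(C)(C)[C@@H]2C=C[C@@](C)(CC(=O)O)[C@H]12 | intermediate
21 | iodolactone: γ-lactone O on C-8 cis to Ca, I on C-7 trans to O | CC(C)(C)[Si](c5ccccc5)(c6ccccc6)O[C@@H]1CCCC(C)(C)[C@@H]2[C@H](I)[C@H]3OC(=O)C[C@@]3(C)[C@H]12 | intermediate
22 | (S)-but-3-ene-1,2-diol | C=C[C@H](O)CO | starting material
23 | acryloyl chloride | C=CC(=O)Cl | starting material
24 | (S)-2-hydroxybut-3-en-1-yl acrylate | C=C[C@H](O)COC(=O)C=C | intermediate
25 | (S)-2-(tert-butyldimethylsilyloxy)but-3-en-1-yl acrylate | C=C[C@H](O[Si](C)(C)C(C)(C)C)COC(=O)C=C | intermediate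
26 | (S)-5-(tert-butyldimethylsilyloxy)-5,6-dihydro-2H-pyran-2-one | O=C1C=C[C@H](O[Si](C)(C)C(C)(C)C)CO1 | intermediate
27 | sodium enolate of the Michael adduct | CC(C)(C)[Si](c5ccccc5)(c6ccccc6)O[C@@H]1CCCC(C)(C)[C@@H]2[C@H](I)[C@H]3OC(=O)[C@H]([C@@H]4C=C([O-])OC[C@H]4O[Si](C)(C)C(C)(C)C)[C@@]3(C)[C@H]12.[Na+] | intermediate
28 | Michael–hydroxylation product: Ca bears the 3-hydroxy-5-silyloxy-2-oxotetrahydropyran-4-yl group, OH and OTBS trans to Ca | CC(C)(C)[Si](c5ccccc5)(c6ccccc6)O[C@@H]1CCCC(C)(C)[C@@H]2[C@H](I)[C@H]3OC(=O)[C@H]([C@@H]4[C@@H](O)C(=O)OC[C@H]4O[Si](C)(C)C(C)(C)C)[C@@]3(C)[C@H]12 | intermediate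
29 | seco acid: C-7=C-8 alkene, Ca–CO2H, hydroxy δ-lactone | CC(C)(C)[Si](c5ccccc5)(c6ccccc6)O[C@@H]1CCCC(C)(C)[C@@H]2C=C[C@@](C)([C@H](C(=O)O)[C@@H]3[C@@H](O)C(=O)OC[C@H]3O[Si](C)(C)C(C)(C)C)[C@H]12 | intermediate
30 | bis-lactone: γ-lactone (Ca carboxyl to Ce oxygen) trans-fused to the δ-lactone, C-7=C-8 | CC(C)(C)[Si](c5ccccc5)(c6ccccc6)O[C@@H]1CCCC(C)(C)[C@@H]2C=C[C@@](C)([C@@H]3C(=O)O[C@H]4C(=O)OC[C@@H](O[Si](C)(C)C(C)(C)C)[C@H]34)[C@H]12 | intermediate
31 | saturated bis-lactone | CC(C)(C)[Si](c5ccccc5)(c6ccccc6)O[C@@H]1CCCC(C)(C)[C@@H]2CC[C@@](C)([C@@H]3C(=O)O[C@H]4C(=O)OC[C@@H](O[Si](C)(C)C(C)(C)C)[C@H]34)[C@H]12 | intermediate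
32 | hydroxy ester: γ-lactone with Ce–CO2Me (trans to the Cb side chain) and CH(OTBS)–CH2OH side chain | CC(C)(C)[Si](c5ccccc5)(c6ccccc6)O[C@@H]1CCCC(C)(C)[C@@H]2CC[C@@](C)([C@@H]3C(=O)O[C@@H](C(=O)OC)[C@@H]3[C@@H](CO)O[Si](C)(C)C(C)(C)C)[C@H]12 | intermediate
33 | carboxylic acid: as 32 with CH(OTBS)–CO2H | CC(C)(C)[Si](c5ccccc5)(c6ccccc6)O[C@@H]1CCCC(C)(C)[C@@H]2CC[C@@](C)([C@@H]3C(=O)O[C@@H](C(=O)OC)[C@@H]3[C@@H](C(=O)O)O[Si](C)(C)C(C)(C)C)[C@H]12 | intermediate
34 | lactol acid (anomeric mixture) | CC(C)(C)[Si](c5ccccc5)(c6ccccc6)O[C@@H]1CCCC(C)(C)[C@@H]2CC[C@@](C)([C@@H]3C(O)O[C@@H](C(=O)OC)[C@@H]3[C@@H](C(=O)O)O[Si](C)(C)C(C)(C)C)[C@H]12 | intermediate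
35 | silylated bicycle: 2,7-dioxabicyclo[3.2.1]octan-3-one with OTBS on the C(OAc) carbon | CC(C)(C)[Si](c5ccccc5)(c6ccccc6)O[C@@H]1CCCC(C)(C)[C@@H]2CC[C@@](C)([C@@H]3[C@@H]4OC(=O)[C@@H](O[Si](C)(C)C(C)(C)C)[C@H]3[C@H](C(=O)OC)O4)[C@H]12 | intermediate
36 | hydroxy bicycle | CC(C)(C)[Si](c5ccccc5)(c6ccccc6)O[C@@H]1CCCC(C)(C)[C@@H]2CC[C@@](C)([C@@H]3[C@@H]4OC(=O)[C@@H](O)[C@H]3[C@H](C(=O)OC)O4)[C@H]12 | intermediate
37 | acetate, C-1 OTBDPS | CC(C)(C)[Si](c5ccccc5)(c6ccccc6)O[C@@H]1CCCC(C)(C)[C@@H]2CC[C@@](C)([C@@H]3[C@@H]4OC(=O)[C@@H](OC(C)=O)[C@H]3[C@H](C(=O)OC)O4)[C@H]12 | intermediate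
38 | C-1 alcohol | O[C@@H]1CCCC(C)(C)[C@@H]2CC[C@@](C)([C@@H]3[C@@H]4OC(=O)[C@@H](OC(C)=O)[C@H]3[C@H](C(=O)OC)O4)[C@H]12 | intermediate
39 | C-1 ketone | O=C1CCCC(C)(C)[C@@H]2CC[C@@](C)([C@@H]3[C@@H]4OC(=O)[C@@H](OC(C)=O)[C@H]3[C@H](C(=O)OC)O4)[C@H]12 | intermediate
40 | CNP0215240.1 | C=C1CCCC(C)(C)[C@@H]2CC[C@@](C)([C@@H]3[C@@H]4OC(=O)[C@@H](OC(C)=O)[C@H]3[C@H](C(=O)OC)O4)[C@H]12 | target

## Step count and risks

Total step count: 29. Longest linear sequence: 25 steps (steps 1–4, 6–16 and 20–29).

**Step 20.** The hindered sodium enolate may take the γ-proton of 26 instead of adding to it, which opens the pyranone by β-elimination. The adduct may also revert, or the secondary iodide may be lost by base-induced elimination. The fallback replaces the metal enolate addition by a Lewis-acid Mukaiyama–Michael reaction and sets out from 21. Treatment with LiN(iPr)2 and Me3SiCl in THF at −78 °C should give the silyl ketene acetal of the iodolactone F1. With 26 and catalytic Me3SiOTf in CH2Cl2 at −78 °C, F1 should add on the same faces to give the silyl ketene acetal of the adduct F2. Rubottom oxidation of F2 with dimethyldioxirane in acetone at −78 °C and a citric acid work-up should deliver the hydroxy lactone, and the route is rejoined at 28.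

**Step 11.** Hydrogen instead of the acyl carbon may migrate to give a 1,2-dione, or a long-lived cation may lose the stereochemical link between epoxide face and Cq. The fallback keeps the 1,2-shift onto C-9 but lets a silyloxy-bearing carbon migrate, and sets out from 14. NaBH4 in MeOH at 0 °C should give the epoxy alcohol F3 (either C-8 epimer serves). Et3SiCl and imidazole in DMF should give the epoxy silyl ether F4. MeAl(OAr)2 (Ar = 4-bromo-2,6-di-tert-butylphenyl) in CH2Cl2 at −78 °C should open the epoxide at C-9 with anti migration of C-8 to give the β-silyloxy aldehyde F5. HF·pyridine in THF at 0 °C should free the β-hydroxy aldehyde F6, and Dess–Martin periodinane should oxidise its secondary alcohol, so that the route is rejoined at 15.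

**Step 6.** The γ,γ-disubstituted enone may react slowly, the diene may add in a Mukaiyama–Michael sense without ring closure, or the catalyst may discriminate the enone faces poorly. The fallback gives up asymmetric catalysis for a resolution and sets out from 7 and 9. EtAlCl2 in CH2Cl2 at −78 °C should give the racemic adduct F7, and LiAlH4 in Et2O at −78 °C the racemic alcohol F8. Esterification with (S)-2-methoxy-2-phenylacetic acid (DCC, DMAP, CH2Cl2) should give two diastereomeric esters: the ester of 11, F9, and the ester of its enantiomer, F10, which are separated by chromatography. LiAlH4 in Et2O at 0 °C cleaves F9, and the route is rejoined at 11.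

Further compounds
F1 | step 20 | silyl ketene acetal of the iodolactone | CC(C)(C)[Si](c5ccccc5)(c6ccccc6)O[C@@H]1CCCC(C)(C)[C@@H]2[C@H](I)[C@H]3OC(O[Si](C)(C)C)=C[C@@]3(C)[C@H]12
F2 | step 20 | silyl ketene acetal of the adduct | CC(C)(C)[Si](c5ccccc5)(c6ccccc6)O[C@@H]1CCCC(C)(C)[C@@H]2[C@H](I)[C@H]3OC(=O)[C@H]([C@@H]4C=C(O[Si](C)(C)C)OC[C@H]4O[Si](C)(C)C(C)(C)C)[C@@]3(C)[C@H]12
F3 | step 11 | epoxy alcohol (C-8 OH drawn cis to the epoxide) | CC(C)(C)[Si](c5ccccc5)(c6ccccc6)O[C@@H]1CCCC(C)(C)[C@@H]2C[C@@H](O)[C@H]3O[C@@]3(C)[C@H]12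
F4 | step 11 | epoxy triethylsilyl ether | CC(C)(C)[Si](c5ccccc5)(c6ccccc6)O[C@@H]1CCCC(C)(C)[C@@H]2C[C@@H](O[Si](CC)(CC)CC)[C@H]3O[C@@]3(C)[C@H]12
F5 | step 11 | β-silyloxy aldehyde (cis-hydroazulene, C-8 OSiEt3, Cq with CH3 and CHO) | CC(C)(C)[Si](c5ccccc5)(c6ccccc6)O[C@@H]1CCCC(C)(C)[C@@H]2C[C@@H](O[Si](CC)(CC)CC)[C@@](C)(C=O)[C@H]12
F6 | step 11 | β-hydroxy aldehyde | CC(C)(C)[Si](c5ccccc5)(c6ccccc6)O[C@@H]1CCCC(C)(C)[C@@H]2C[C@@H](O)[C@@](C)(C=O)[C@H]12
F7 | step 6 | racemic Diels–Alder adduct (10 and its enantiomer) | O=C1CCCC(C)(C)[C@@H]2CC(O[Si](C)(C)C(C)(C)C)=C[C@H](C)[C@H]12.O=C1CCCC(C)(C)[C@H]2CC(O[Si](C)(C)C(C)(C)C)=C[C@@H](C)[C@@H]12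
F8 | step 6 | racemic C-1 alcohol (11 and its enantiomer) | O[C@@H]1CCCC(C)(C)[C@@H]2CC(O[Si](C)(C)C(C)(C)C)=C[C@H](C)[C@H]12.O[C@H]1CCCC(C)(C)[C@H]2CC(O[Si](C)(C)C(C)(C)C)=C[C@@H](C)[C@@H]12
F9 | step 6 | (S)-2-methoxy-2-phenylacetate of 11 | CO[C@@H](c5ccccc5)C(=O)O[C@@H]1CCCC(C)(C)[C@@H]2CC(O[Si](C)(C)C(C)(C)C)=C[C@H](C)[C@H]12
F10 | step 6 | (S)-2-methoxy-2-phenylacetate of the enantiomer of 11 | CO[C@@H](c5ccccc5)C(=O)O[C@H]1CCCC(C)(C)[C@H]2CC(O[Si](C)(C)C(C)(C)C)=C[C@@H](C)[C@@H]12
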